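The route rests on disconnecting the O1–C9a aryl ether bond of the oxepine ring. In the benzene ring C9a sits para to C7, the carbon that carries the side-chain carbonyl; with C7 held as a formyl group, a fluorine on C9a becomes displaceable. A single intramolecular SNAr by the alkoxide of a (Z)-allylic alcohol therefore makes O1–C9a and closes the seven-membered ring at once. The cyclisation substrate is 4-fluoro-2,6-bis(methoxymethoxy)benzaldehyde bearing a (Z)-4-hydroxy-3-methylbut-2-enyl chain at C3; its olefin geometry is fixed earlier by syn-carbocupration of an alkynoate. The formyl group afterwards receives the arylethyl side chain.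

Key step: step 9

Remarks on the chemistry:
- The (Z)-allylic bromide is built from an alkynoate, because monosilylation of (Z)-2-methylbut-2-ene-1,4-diol would not reliably tell its two primary allylic hydroxyls apart.
- n-BuLi is assumed to deprotonate 1-fluoro-3,5-bis(methoxymethoxy)benzene mainly between the two acetal oxygens; a path that does not depend on this is given with the fallbacks.

Step 1
Reactants: 1 tert-butyldimethyl(prop-2-yn-1-yloxy)silane
Product: 3 methyl 4-[(tert-butyldimethylsilyl)oxy]but-2-ynoate, via lithium acetylide 2 (not isolated)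
Conditions: n-BuLi, THF, −78 °C; ClCO2Me, −78 → 0 °C
Reagents that add atoms: methyl chloroformate, COC(=O)Cl
Why: Deprotonation of the terminal alkyne and C-acylation of the lithium acetylide with a chloroformate is a standard alkynoate synthesis that a primary silyl ether tolerates.

Step 2
Reactants: 3 methyl 4-[(tert-butyldimethylsilyl)oxy]but-2-ynoate
Product: 4 methyl (Z)-4-[(tert-butyldimethylsilyl)oxy]-3-methylbut-2-enoate
Conditions: Me2CuLi (from CuI and MeLi), THF, −78 °C; sat. aq. NH4Cl at −78 °C
Reagents that add atoms: lithium dimethylcuprate, [Li+].C[Cu-]C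
Why: Syn carbocupration (conjugate addition of a lithium dialkylcuprate to an alkynoate) followed by protonation at −78 °C places the new methyl and the α-hydrogen cis, so the ester and the silyloxymethyl group should end up cis, which is the (Z)-enoate.

Step 3
Reactants: 4 methyl (Z)-4-[(tert-butyldimethylsilyl)oxy]-3-methylbut-2-enoate
Product: 5 (Z)-4-[(tert-butyldimethylsilyl)oxy]-3-methylbut-2-en-1-ol
Conditions: i-Bu2AlH (2.2 equiv), CH2Cl2, −78 °C; aq. KNa tartrate
Reagents that add atoms: none
Why: 1,2-Reduction of an α,β-unsaturated ester with i-Bu2AlH should give the allylic alcohol without touching the olefin geometry or the silyl ether.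

Step 4
Reactants: 5 (Z)-4-[(tert-butyldimethylsilyl)oxy]-3-methylbut-2-en-1-ol
Product: 6 [(Z)-4-bromo-2-methylbut-2-enyl]oxy(tert-butyl)dimethylsilane
Conditions: CBr4, PPh3, CH2Cl2, −20 → 0 °C
Reagents that add atoms: carbon tetrabromide, BrC(Br)(Br)Br
Why: Appel bromination converts the primary allylic alcohol into the bromide under neutral conditions by SN2 displacement of the oxyphosphonium group, which should preserve the Z olefin (the bromide is used at once).

Step 5
Reactants: 7 5-fluororesorcinol (5-fluorobenzene-1,3-diol)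
Product: 8 1-fluoro-3,5-bis(methoxymethoxy)benzene
Conditions: NaH, DMF, 0 °C; MOMCl, 0 °C → rt
Reagents that add atoms: chloromethyl methyl ether (MOMCl), COCCl
Why: Williamson-type O-alkylation of the bis-phenoxide installs two acetal groups that survive strong base and later direct the lithiation.

Step 6
Reactants: 8 1-fluoro-3,5-bis(methoxymethoxy)benzene
Product: 10 4-fluoro-2,6-bis(methoxymethoxy)benzaldehyde, via aryllithium 9 (not isolated)
Conditions: n-BuLi, THF, −78 → −40 °C; DMF, −78 °C → rt; H2O
Reagents that add atoms: N,N-dimethylformamide, CN(C)C=O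
Why: Directed ortho-metalation at the carbon flanked by two chelating acetal oxygens should be kinetically preferred with n-BuLi over deprotonation beside fluorine, and formylation of the aryllithium with DMF gives a symmetric aldehyde that is easily told from its isomer.

Step 7
Reactants: 10 4-fluoro-2,6-bis(methoxymethoxy)benzaldehyde and 6 [(Z)-4-bromo-2-methylbut-2-enyl]oxy(tert-butyl)dimethylsilane
Product: 14 3-[(Z)-4-(tert-butyldimethylsilyloxy)-3-methylbut-2-enyl]-4-fluoro-2,6-bis(methoxymethoxy)benzaldehyde, via lithium α-amino alkoxide 11 (not isolated), via ring-lithiated α-amino alkoxide 12 (not isolated), via arylcopper 13 (not isolated)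
Conditions: Me2NCH2CH2N(Li)Me (from the amine and n-BuLi), THF, −78 → −40 °C; s-BuLi, −78 °C; CuBr·SMe2, −78 °C; 6, −78 → −30 °C; H2O
Reagents that add atoms: none
Why: In situ protection of the aldehyde as a lithium α-amino alkoxide, directed lithiation at the only remaining type of ring C–H (between F and OMOM, held at −78 °C to prevent loss of LiF), transmetalation to copper and SN2 allylation at the unhindered CH2Br terminus should give the C-allylated aldehyde with the Z olefin untouched.

Step 8
Reactants: 14 3-[(Z)-4-(tert-butyldimethylsilyloxy)-3-methylbut-2-enyl]-4-fluoro-2,6-bis(methoxymethoxy)benzaldehyde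
Product: 15 4-fluoro-3-[(Z)-4-hydroxy-3-methylbut-2-enyl]-2,6-bis(methoxymethoxy)benzaldehyde
Conditions: Bu4NF, AcOH, THF, 0 °C → rt
Reagents that add atoms: none
Why: Fluoride-mediated desilylation buffered with acetic acid should free the primary allylic alcohol without base-induced reaction at the aldehyde or the aryl fluoride.

Step 9
Reactants: 15 4-fluoro-3-[(Z)-4-hydroxy-3-methylbut-2-enyl]-2,6-bis(methoxymethoxy)benzaldehyde
Product: 17 6,8-bis(methoxymethoxy)-3-methyl-2,5-dihydro-1-benzoxepine-7-carbaldehyde, via potassium alkoxide 16 (not isolated)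
Conditions: KOtBu (1.2 equiv), THF (0.02 M), 0 °C → rt
Reagents that add atoms: none
Why: KOtBu converts the allylic alcohol into potassium alkoxide 16, which adds to the fluorine-bearing carbon to give a Meisenheimer anion whose charge is relayed through C7 onto the formyl oxygen, and loss of fluoride restores the arene (addition–elimination SNAr). The closest known reaction type is the intramolecular SNAr etherification of para-acyl fluoroarenes to seven-membered aryl ethers. The one ring formed, the oxepine, closes by 7-exo-trig attack, counted with respect to the C9–C9a bond of the arene. No stereocentre is created. The step needs selectivity for C9a over intermolecular substitution and over the carbonyl: only C9a combines para-formyl activation with a leaving group, the Z olefin holds the oxygen within reach so that cyclisation at high dilution should outrun dimerisation, and the formyl group cannot be enolised and switched off by base, while alkoxide addition to it is reversible and unproductive.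

Step 10
Reactants: 18 2-(3,4-dihydroxyphenyl)ethanol
Product: 19 2-[3,4-bis(methoxymethoxy)phenyl]ethanol
Conditions: MOMCl (2.1 equiv), K2CO3, acetone, 0 °C → rt
Reagents that add atoms: chloromethyl methyl ether (MOMCl), COCCl
Why: Carbonate ionises only the phenols, so Williamson alkylation with a limited amount of MOMCl should cap both phenolic oxygens and leave the primary alcohol free.

Step 11
Reactants: 19 2-[3,4-bis(methoxymethoxy)phenyl]ethanol
Product: 20 4-(2-bromoethyl)-1,2-bis(methoxymethoxy)benzene
Conditions: CBr4, PPh3, CH2Cl2, 0 °C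
Reagents that add atoms: carbon tetrabromide, BrC(Br)(Br)Br
Why: Appel bromination of the primary alcohol runs under neutral conditions that aryl MOM ethers tolerate.

Step 12
Reactants: 20 4-(2-bromoethyl)-1,2-bis(methoxymethoxy)benzene and 17 6,8-bis(methoxymethoxy)-3-methyl-2,5-dihydro-1-benzoxepine-7-carbaldehyde
Product: 22 1-[6,8-bis(methoxymethoxy)-3-methyl-2,5-dihydro-1-benzoxepin-7-yl]-3-[3,4-bis(methoxymethoxy)phenyl]propan-1-ol (racemic), via Grignard reagent 21 (not isolated)
Conditions: 20, Mg, THF, rt → 40 °C; then 17, THF, 0 °C → rt; H2O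
Reagents that add atoms: none
Why: Grignard formation from the primary bromide and 1,2-addition to the non-enolisable aldehyde should give the secondary benzylic alcohol as a racemate, which does not matter because the carbinol stereocentre is removed in the next step.

Step 13
Reactants: 22 1-[6,8-bis(methoxymethoxy)-3-methyl-2,5-dihydro-1-benzoxepin-7-yl]-3-[3,4-bis(methoxymethoxy)phenyl]propan-1-ol
Product: 23 1-[6,8-bis(methoxymethoxy)-3-methyl-2,5-dihydro-1-benzoxepin-7-yl]-3-[3,4-bis(methoxymethoxy)phenyl]propan-1-one
Conditions: Dess–Martin periodinane, CH2Cl2, 0 °C → rt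
Reagents that add atoms: none
Why: Dess–Martin oxidation of a secondary benzylic alcohol to the aryl ketone is mild enough to leave the trisubstituted olefin, the allylic aryl ether and the MOM acetals intact.

Step 14
Reactants: 23 1-[6,8-bis(methoxymethoxy)-3-methyl-2,5-dihydro-1-benzoxepin-7-yl]-3-[3,4-bis(methoxymethoxy)phenyl]propan-1-one
Product: 24 1-(6,8-dihydroxy-3-methyl-2,5-dihydro-1-benzoxepin-7-yl)-3-(3,4-dihydroxyphenyl)propan-1-one (target)
Conditions: 3 M aq. HCl, MeOH, 40 °C
Reagents that add atoms: none
Why: Acid-catalysed acetal exchange with methanol should remove all four MOM groups, the two ortho to the ketone being especially labile, under conditions mild enough for the allylic aryl ether of the dihydrooxepine.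

Compound list
1 | tert-butyldimethyl(prop-2-yn-1-yloxy)silane | C#CCO[Si](C)(C)C(C)(C)C | starting material
2 | 3-(tert-butyldimethylsilyloxy)prop-1-ynyllithium | [Li]C#CCO[Si](C)(C)C(C)(C)C | intermediate
3 | methyl 4-[(tert-butyldimethylsilyl)oxy]but-2-ynoate | COC(=O)C#CCO[Si](C)(C)C(C)(C)C | intermediate
4 | methyl (Z)-4-[(tert-butyldimethylsilyl)oxy]-3-methylbut-2-enoate | COC(=O)/C=C(C)\CO[Si](C)(C)C(C)(C)C | intermediate
5 | (Z)-4-[(tert-butyldimethylsilyl)oxy]-3-methylbut-2-en-1-ol | OC/C=C(C)\CO[Si](C)(C)C(C)(C)C | intermediate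
6 | [(Z)-4-bromo-2-methylbut-2-enyl]oxy(tert-butyl)dimethylsilane | BrC/C=C(C)\CO[Si](C)(C)C(C)(C)C | intermediate
7 | 5-fluororesorcinol (5-fluorobenzene-1,3-diol) | Oc1cc(O)cc(F)c1 | starting material
8 | 1-fluoro-3,5-bis(methoxymethoxy)benzene | COCOc1cc(F)cc(OCOC)c1 | intermediate
9 | [4-fluoro-2,6-bis(methoxymethoxy)phenyl]lithium | [Li]c1c(OCOC)cc(F)cc1OCOC | intermediate
10 | 4-fluoro-2,6-bis(methoxymethoxy)benzaldehyde | O=Cc1c(OCOC)cc(F)cc1OCOC | intermediate
11 | lithium [4-fluoro-2,6-bis(methoxymethoxy)phenyl]{[2-(dimethylamino)ethyl](methyl)amino}methanolate (α-amino alkoxide of 10, racemic) | [Li+].[O-]C(N(C)CCN(C)C)c1c(OCOC)cc(F)cc1OCOC | intermediate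
12 | 11 lithiated at ring C3, the carbon between F and OMOM | [Li+].[O-]C(N(C)CCN(C)C)c1c(OCOC)cc(F)c([Li])c1OCOC | intermediate
13 | arylcopper corresponding to 12 (Cu in place of the ring Li) | [Li+].[O-]C(N(C)CCN(C)C)c1c(OCOC)cc(F)c([Cu])c1OCOC | intermediate
14 | 3-[(Z)-4-(tert-butyldimethylsilyloxy)-3-methylbut-2-enyl]-4-fluoro-2,6-bis(methoxymethoxy)benzaldehyde | O=Cc1c(OCOC)cc(F)c(C/C=C(C)\CO[Si](C)(C)C(C)(C)C)c1OCOC | intermediate
15 | 4-fluoro-3-[(Z)-4-hydroxy-3-methylbut-2-enyl]-2,6-bis(methoxymethoxy)benzaldehyde | O=Cc1c(OCOC)cc(F)c(C/C=C(C)\CO)c1OCOC | intermediate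
16 | potassium (Z)-4-[6-fluoro-3-formyl-2,4-bis(methoxymethoxy)phenyl]-2-methylbut-2-en-1-olate | [K+].[O-]C/C(C)=C\Cc1c(F)cc(OCOC)c(C=O)c1OCOC | intermediate
17 | 6,8-bis(methoxymethoxy)-3-methyl-2,5-dihydro-1-benzoxepine-7-carbaldehyde | CC1=CCc2c(cc(OCOC)c(C=O)c2OCOC)OC1 | intermediate
18 | 2-(3,4-dihydroxyphenyl)ethanol | OCCc1ccc(O)c(O)c1 | starting material
19 | 2-[3,4-bis(methoxymethoxy)phenyl]ethanol | COCOc1ccc(CCO)cc1OCOC | intermediate
20 | 4-(2-bromoethyl)-1,2-bis(methoxymethoxy)benzene | COCOc1ccc(CCBr)cc1OCOC | intermediate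
21 | 2-[3,4-bis(methoxymethoxy)phenyl]ethylmagnesium bromide | COCOc1ccc(CC[Mg]Br)cc1OCOC | intermediate
22 | 1-[6,8-bis(methoxymethoxy)-3-methyl-2,5-dihydro-1-benzoxepin-7-yl]-3-[3,4-bis(methoxymethoxy)phenyl]propan-1-ol (racemic) | CC1=CCc2c(cc(OCOC)c(C(O)CCc3ccc(OCOC)c(OCOC)c3)c2OCOC)OC1 | intermediate
23 | 1-[6,8-bis(methoxymethoxy)-3-methyl-2,5-dihydro-1-benzoxepin-7-yl]-3-[3,4-bis(methoxymethoxy)phenyl]propan-1-one | CC1=CCc2c(cc(OCOC)c(C(=O)CCc3ccc(OCOC)c(OCOC)c3)c2OCOC)OC1 | intermediate
24 | 1-(6,8-dihydroxy-3-methyl-2,5-dihydro-1-benzoxepin-7-yl)-3-(3,4-dihydroxyphenyl)propan-1-one | CC1=CCc2c(cc(O)c(C(=O)CCc3ccc(O)c(O)c3)c2O)OC1 | target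

Total step count: 14
Longest linear sequence: 10 steps (steps 1–4, 7–9, 12–14)

Steps most likely to fail

1. Step 7. What may go wrong: incomplete masking of the formyl group, so that s-BuLi adds to the carbonyl, or loss of LiF from the ortho-fluoro aryllithium before copper transfer. Fallback: an isolable aminal replaces the transient mask. Setting out from 10, condensation with N,N′-dimethylethane-1,2-diamine (toluene, MgSO4, rt) should give 2-[4-fluoro-2,6-bis(methoxymethoxy)phenyl]-1,3-dimethylimidazolidine F1. Treatment with s-BuLi (THF, −78 °C) should give the ring-lithiated imidazolidine F2, CuBr·SMe2 the arylcopper F3, and bromide 6 the allylated aminal 2-{3-[(Z)-4-(tert-butyldimethylsilyloxy)-3-methylbut-2-enyl]-4-fluoro-2,6-bis(methoxymethoxy)phenyl}-1,3-dimethylimidazolidine F4. Brief hydrolysis with 5% aqueous oxalic acid in THF at 0 °C should release the aldehyde, and the route is rejoined at 14.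

2. Step 9. What may go wrong: ring closure too slow on an arene enriched by two acetal oxygens, so that hydride transfer from the alkoxide to the formyl group or intermolecular substitution takes over. Fallback: the oxepine is closed at C3=C4 by ring-closing metathesis, and the aryl ether is made intermolecularly with a simple alkoxide that can be used in excess. Setting out from 10, the masked lithiation of step 7 (through 11, 12 and 13) with allyl bromide in place of 6 should give 3-allyl-4-fluoro-2,6-bis(methoxymethoxy)benzaldehyde F5. Intermolecular SNAr with 2-methylprop-2-en-1-ol (NaH, DMF, 0 °C → rt) should give 3-allyl-4-[(2-methylprop-2-enyl)oxy]-2,6-bis(methoxymethoxy)benzaldehyde F6. Ring-closing metathesis with second-generation Grubbs catalyst, (H2IMes)(PCy3)Cl2Ru=CHPh, in CH2Cl2 at 40 °C should then deliver 17, where the route is rejoined.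

3. Step 6. What may go wrong: competing deprotonation beside fluorine, followed by LiF elimination to an aryne and loss of material. Fallback: the regiochemistry is set by electrophilic iodination and halogen–metal exchange. Setting out from 7, I2 and NaHCO3 in water–THF at 0 °C should iodinate between the two hydroxyls to give 5-fluoro-2-iodobenzene-1,3-diol F7. NaH and MOMCl in DMF should give 5-fluoro-2-iodo-1,3-bis(methoxymethoxy)benzene F8. Iodine–lithium exchange with n-BuLi (THF, −78 °C) generates the aryllithium 9 directly, where the route is rejoined before the DMF quench.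

Further compounds
F1 | step 7 | 2-[4-fluoro-2,6-bis(methoxymethoxy)phenyl]-1,3-dimethylimidazolidine | CN1CCN(C)C1c1c(OCOC)cc(F)cc1OCOC
F2 | step 7 | F1 lithiated at the ring carbon between F and OMOM | CN1CCN(C)C1c1c(OCOC)cc(F)c([Li])c1OCOC
F3 | step 7 | arylcopper corresponding to F2 | CN1CCN(C)C1c1c(OCOC)cc(F)c([Cu])c1OCOC
F4 | step 7 | 2-{3-[(Z)-4-(tert-butyldimethylsilyloxy)-3-methylbut-2-enyl]-4-fluoro-2,6-bis(methoxymethoxy)phenyl}-1,3-dimethylimidazolidine | CN1CCN(C)C1c1c(OCOC)cc(F)c(C/C=C(C)\CO[Si](C)(C)C(C)(C)C)c1OCOC
F5 | step 9 | 3-allyl-4-fluoro-2,6-bis(methoxymethoxy)benzaldehyde | O=Cc1c(OCOC)cc(F)c(CC=C)c1OCOC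
F6 | step 9 | 3-allyl-4-[(2-methylprop-2-enyl)oxy]-2,6-bis(methoxymethoxy)benzaldehyde | O=Cc1c(OCOC)cc(OCC(C)=C)c(CC=C)c1OCOC
F7 | step 6 | 5-fluoro-2-iodobenzene-1,3-diol | Oc1cc(F)cc(O)c1I
F8 | step 6 | 5-fluoro-2-iodo-1,3-bis(methoxymethoxy)benzene | COCOc1cc(F)cc(OCOC)c1I
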